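**Plan** (labdane numbering; β = face of the C10 methyl)
- Retrosynthetic cuts, in order: C13–C14 and C15–O of the dihydrofuran (one [3+2] event); O9–C13 (iodoetherification) and C9–C11 (organocerium); C7–O and C8–O (directed epoxidation, SN2 opening); C1–C10 and C4–C5 (Diels–Alder).
- Forward: ring A is annulated onto 2,6-dimethylbenzoquinone (ring B) by a catalytic asymmetric Diels–Alder reaction that also makes the cis ring fusion; ring B is then oxygenated, the oxolane closed, the dihydrofuran added, and three unmasking steps finish.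
- Enabling feature: C13 carries the oxolane oxygen (the O between C9 and C13) and the CH2–O carbon C16. A spiro-epoxide across C13–C16 therefore ionises to a ring-oxygen-stabilised C13 oxocarbenium ion beside an O16 nucleophile, and an acetaldehyde enol silane (C14 nucleophilic, C15 electrophilic) spans this pair.
- Stereochemistry: C5 and C10 come from the catalyst-controlled cycloaddition (cis fusion is intrinsic). C9 (convex-face addition), C8 and C7 (hydroxyl-directed epoxidation, inversion at C7) and C13 (facial bias of the folded cis-decalin) are relayed by the substrate.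
- C6 stays a silyl ether until the penultimate step, so the 5β-H next to the ketone never meets base.

Key step: step 12

**Remarks**
- The target is read as (5R,7R,8R,9S,10S,13S): 5β-H and 10β-CH3 (cis-fused decalin), 7β-OH, 8α-OAc, 9α-O, with C14 on the oxolane face syn to C8. The side chain is C11, C12, C13, C16; C17 is on C8, C20 on C10.
- Assumption: the (R)-configured catalyst of step 1 is taken to give the enantiomer shown; if it gives the antipode, the (S)-catalyst is used.
- The iodoether stage is a C13-epimer mixture and the lactol stage a C15-anomer mixture; both centres become trigonal later.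

**Route**

Step 1
Reactants: 1 2,6-dimethyl-1,4-benzoquinone; 2 4-methylpenta-1,3-diene
Product: 3 (4aR,8aS)-2,5,5,8a-tetramethyl-4a,5,8,8a-tetrahydronaphthalene-1,4-dione (cis-fused enedione)
Conditions: protonated oxazaborolidine catalyst [(R)-1-(2-methylphenyl)-3,3-diphenyltetrahydro-1H,3H-pyrrolo[1,2-c][1,3,2]oxazaborole + HN(SO2CF3)2] (20 mol %), CH2Cl2, −78 → −20 °C
Reagents that add atoms: none
Why: Enantioselective Lewis-acid-catalysed Diels–Alder reaction: the catalyst binds the less hindered, more basic carbonyl flanked by two CH groups, so the methyl-bearing β-carbon becomes the electrophilic terminus and pairs with the unsubstituted diene terminus while the gem-dimethyl terminus bonds to the CH carbon, suprafacial addition makes C5–H and C10–CH3 cis, and the chiral cation blocks one of the two enantiotopic faces of the quinone.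

Step 2
Reactants: 3 cis-fused enedione
Product: 4 (4S,4aR,8aS)-4-hydroxy-2,5,5,8a-tetramethyl-4a,5,8,8a-tetrahydronaphthalen-1(4H)-one (6α-hydroxy enone)
Conditions: NaBH4, CeCl3·7H2O, MeOH, −78 °C
Reagents that add atoms: none
Why: Luche 1,2-reduction: the C6 carbonyl (flanked by C5–H and C7–H) reacts in preference to the C9 carbonyl (flanked by quaternary C10 and methylated C8), and hydride enters from the convex β-face away from the C4 gem-dimethyl group, giving the 6α-alcohol as a temporary stereocentre that masks the ketone.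

Step 3
Reactants: 4 6α-hydroxy enone
Product: 5 6α-(tert-butyldimethylsilyloxy) enone
Conditions: tBuMe2SiOTf, 2,6-lutidine, CH2Cl2, −78 → 0 °C
Reagents that add atoms: tert-butyldimethylsilyl triflate CC(C)(C)[Si](C)(C)OS(=O)(=O)C(F)(F)F
Why: Silyl ether formation with the reactive triflate protects the hindered secondary alcohol and leaves the enone untouched.

Step 4
Reactants: 5 silyl ether
Product: 6 (4S,4aR,8aS)-4-(tert-butyldimethylsilyloxy)-2,5,5,8a-tetramethyl-4a,5,6,7,8,8a-hexahydronaphthalen-1(4H)-one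
Conditions: H2 (4 atm), RhCl(PPh3)3 (5 mol %), benzene, rt
Reagents that add atoms: none
Why: Homogeneous hydrogenation with this rhodium catalyst discriminates by substitution, so the cis-disubstituted ring A alkene is reduced and the trisubstituted conjugated C7=C8 bond is kept; no stereocentre is formed.

Step 5
Reactants: 6 ring-A-saturated enone; 7 but-3-enylmagnesium bromide
Product: 8 (5β)-6α-(tert-butyldimethylsilyloxy)-14,15-dinorlabda-7,13(16)-dien-9α-ol
Conditions: CeCl3 (anhydrous), THF, −78 → 0 °C; aq. NH4Cl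
Reagents that add atoms: none
Why: Organocerium 1,2-addition suppresses enolisation and conjugate addition at this hindered cyclohexenone carbonyl, and the nucleophile enters from the convex β-face because ring A screens the α-face, so C9 receives the side chain β and the hydroxyl α.

Step 6
Reactants: 8 tertiary allylic alcohol
Product: 9 (5β)-6α-(tert-butyldimethylsilyloxy)-7α,8α-epoxy-14,15-dinorlabd-13(16)-en-9α-ol
Conditions: VO(acac)2 (5 mol %), tBuOOH (1.5 equiv), CH2Cl2, 0 °C → rt
Reagents that add atoms: tert-butyl hydroperoxide CC(C)(C)OO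
Why: Vanadium-catalysed hydroxyl-directed epoxidation delivers oxygen within the vanadate ester of the 9α-alcohol, giving the 7α,8α-epoxide syn to the hydroxyl, while the remote monosubstituted alkene reacts far more slowly.

Step 7
Reactants: 9 epoxy alcohol
Product: 11 (5β)-6α-(tert-butyldimethylsilyloxy)-14,15-dinorlabd-13(16)-ene-7β,8α,9α-triol, via 7β-acetate 10 (not isolated)
Conditions: Ti(OiPr)4 (1.5 equiv), AcOH (3 equiv), CH2Cl2, rt; then K2CO3, MeOH, 0 °C
Reagents that add atoms: acetic acid CC(=O)O
Why: Ti(OiPr)4-mediated opening of a 2,3-epoxy alcohol by a carboxylic acid occurs at the carbon remote from the carbinol (C7; C8 is tertiary and neopentylic, closed to SN2), so anti attack inverts C7 to 7β-O and leaves the epoxide oxygen as the 8α-hydroxyl, and methanolysis of the only ester frees the triol.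

Step 8
Reactants: 11 triol
Product: 12 (5β)-6α-(tert-butyldimethylsilyloxy)-9α,13-epoxy-16-iodo-14,15-dinorlabdane-7β,8α-diol (C13 epimers)
Conditions: N-iodosuccinimide, NaHCO3, MeCN, 0 °C, dark
Reagents that add atoms: N-iodosuccinimide O=C1CCC(=O)N1I
Why: Iodoetherification: 5-exo-trig attack of the 9α-hydroxyl on the iodonium ion of the terminal alkene outpaces the 6-exo (8-OH) and 7-exo (7-OH) modes and forms the oxolane bond O9–C13; the C13 configuration is irrelevant because C13 becomes trigonal in step 11.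

Step 9
Reactants: 12 iodoether diol
Product: 13 7β-allyl carbonate of 12
Conditions: allyl chloroformate, pyridine, CH2Cl2, 0 °C → rt
Reagents that add atoms: allyl chloroformate C=CCOC(=O)Cl
Why: Carbonate formation acylates the secondary 7β-hydroxyl in preference to the tertiary 8α-hydroxyl and installs a group that can be removed last under neutral conditions.

Step 10
Reactants: 13 allyl carbonate
Product: 14 8α-acetate of 13
Conditions: Ac2O, DMAP, Et3N, CH2Cl2, 40 °C
Reagents that add atoms: acetic anhydride CC(=O)OC(C)=O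
Why: DMAP-catalysed (Steglich-type) acetylation of the only free hydroxyl, the tertiary 8α-OH, installs the acetate of the target.

Step 11
Reactants: 14 iodide
Product: 15 (5β)-8α-acetoxy-7β-(allyloxycarbonyloxy)-6α-(tert-butyldimethylsilyloxy)-9α,13-epoxy-14,15-dinorlabd-13(16)-ene (2-methyleneoxolane)
Conditions: AgF, pyridine, rt, dark
Reagents that add atoms: none
Why: E2 dehydrohalogenation as used for 5-deoxy-5-iodofuranosides: silver assists loss of iodide and the only β-hydrogen (C13–H) is removed, giving the exocyclic enol ether without touching the esters, carbonate or silyl ether.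

Step 12
Reactants: 15 exocyclic enol ether; 16 vinyloxytrimethylsilane
Product: 19 spiro-lactol (13S; C15 anomers), via spiro-epoxide 17 (not isolated), via O-trimethylsilyl lactol 18 (not isolated)
Conditions: dimethyldioxirane (acetone), CH2Cl2, −78 → 0 °C, volatiles removed; then 16 (5 equiv), Me3SiOTf (0.2 equiv), 4 Å MS, CH2Cl2, −78 → −40 °C; then AcOH/H2O/THF, 0 °C
Reagents that add atoms: dimethyldioxirane CC1(C)OO1
Why: Proposed new method: dimethyldioxirane should epoxidise the 2-methyleneoxolane to the spiro-epoxide 17 (as with exo-glycals); Me3SiOTf should then open it at C13 to a tertiary oxocarbenium ion stabilised by the oxolane oxygen and flanked by C16–OSiMe3, the enol silane should add through its CH2 terminus (Mukaiyama-type, forms C13–C14), and the silyloxocarbenium ion so formed at C15 should be captured by the C16 oxygen (forms C15–O16) with release of Me3Si+, which turns the catalyst over, so the whole is a formal [3+2] annulation of a C–O dipole equivalent with an enol ether. The closest known reactions are the Lewis-acid-promoted C-glycosylation of 1,2-anhydro sugars with silyl enol ethers and the Lewis-acid [3+2] annulation of aryl oxiranes with alkenes. The new five-membered ring closes by 5-exo-trig attack of O16 on the C15 oxocarbenium ion. C13 is set by the face of attack on the planar (SN1) oxocarbenium ion: C13 hangs from O9 on the concave α-side of the cis-fused decalin, where ring A (C1, C2) walls off the face turned towards C10, so the nucleophile should enter from the face turned towards C8 and C14 ends syn to C8 (13S), while C15 forms as an anomer mixture that is erased in step 13. The step needs this facial selectivity and needs C–C bond formation to outrun proton loss from the oxocarbenium ion; an excess of the small enol silane at low temperature and the non-participating 8-acetate (a seven-membered participation is not expected) are relied on for both.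

Step 13
Reactants: 19 spiro-lactol
Product: 21 (5β,13S)-8α-acetoxy-7β-(allyloxycarbonyloxy)-6α-(tert-butyldimethylsilyloxy)-9α,13;15,16-diepoxylabd-14-ene, via lactol mesylate 20 (not isolated)
Conditions: MeSO2Cl, Et3N, CH2Cl2, −40 °C → rt
Reagents that add atoms: none
Why: Lactol dehydration: O-mesylation, ionisation at C15 and loss of a C14 proton (the only β-hydrogens, since C13 is quaternary) give the 2,3-dihydrofuran, and no other hydroxyl is free.

Step 14
Reactants: 21 silyl ether
Product: 22 6α-alcohol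
Conditions: Bu4NF/AcOH (1:1), THF, rt → 40 °C
Reagents that add atoms: none
Why: Fluoride-mediated desilylation buffered with acetic acid frees the 6α-hydroxyl without strong acid (the spiro enol ether is acid-labile) and without a free alkoxide that could trigger acetyl or carbonate migration.

Step 15
Reactants: 22 6α-alcohol
Product: 23 (5β,13S)-8α-acetoxy-7β-(allyloxycarbonyloxy)-9α,13;15,16-diepoxylabd-14-en-6-one
Conditions: Dess–Martin periodinane, NaHCO3, CH2Cl2, 0 °C → rt
Reagents that add atoms: none
Why: Dess–Martin oxidation under buffered, non-enolising conditions converts the only free alcohol into the C6 ketone, so C5 keeps the 5β-H set in step 1.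

Step 16
Reactants: 23 allyl carbonate ketone
Product: 24 target, (5β,13S)-8α-acetoxy-7β-hydroxy-9α,13;15,16-diepoxylabd-14-en-6-one
Conditions: Pd(PPh3)4 (5 mol %), PhNHMe (3 equiv), THF, rt
Reagents that add atoms: none
Why: Tsuji–Trost deallylation: zerovalent palladium ionises the allyl carbonate, CO2 is lost and the allyl fragment is trapped by the nearly neutral N-methylaniline, releasing the 7β-hydroxyl without acid or base so that C5, the spiro enol ether and the β-acetoxy ketone survive.

**Compound list**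
1 | 2,6-dimethyl-1,4-benzoquinone | CC1=CC(=O)C=C(C)C1=O | starting material
2 | 4-methylpenta-1,3-diene | CC(C)=CC=C | starting material
3 | (4aR,8aS)-2,5,5,8a-tetramethyl-4a,5,8,8a-tetrahydronaphthalene-1,4-dione | CC1=CC(=O)[C@@H]2C(C)(C)C=CC[C@]2(C)C1=O | intermediate
4 | (4S,4aR,8aS)-4-hydroxy-2,5,5,8a-tetramethyl-4a,5,8,8a-tetrahydronaphthalen-1(4H)-one | CC1=C[C@H](O)[C@@H]2C(C)(C)C=CC[C@]2(C)C1=O | intermediate
5 | tert-butyldimethylsilyl ether of 4 | CC1=C[C@H](O[Si](C)(C)C(C)(C)C)[C@@H]2C(C)(C)C=CC[C@]2(C)C1=O | intermediate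
6 | (4S,4aR,8aS)-4-(tert-butyldimethylsilyloxy)-2,5,5,8a-tetramethyl-4a,5,6,7,8,8a-hexahydronaphthalen-1(4H)-one | CC1=C[C@H](O[Si](C)(C)C(C)(C)C)[C@@H]2C(C)(C)CCC[C@]2(C)C1=O | intermediate
7 | but-3-enylmagnesium bromide | C=CCC[Mg]Br | starting material
8 | (5β)-6α-(tert-butyldimethylsilyloxy)-14,15-dinorlabda-7,13(16)-dien-9α-ol | CC1=C[C@H](O[Si](C)(C)C(C)(C)C)[C@@H]2C(C)(C)CCC[C@]2(C)[C@@]1(O)CCC=C | intermediate
9 | (5β)-6α-(tert-butyldimethylsilyloxy)-7α,8α-epoxy-14,15-dinorlabd-13(16)-en-9α-ol | C[C@@]12O[C@@H]1[C@H](O[Si](C)(C)C(C)(C)C)[C@@H]1C(C)(C)CCC[C@]1(C)[C@@]2(O)CCC=C | intermediate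
10 | (5β)-7β-acetoxy-6α-(tert-butyldimethylsilyloxy)-14,15-dinorlabd-13(16)-ene-8α,9α-diol | O[C@]1(C)[C@@H](OC(C)=O)[C@H](O[Si](C)(C)C(C)(C)C)[C@@H]2C(C)(C)CCC[C@]2(C)[C@@]1(O)CCC=C | intermediate
11 | (5β)-6α-(tert-butyldimethylsilyloxy)-14,15-dinorlabd-13(16)-ene-7β,8α,9α-triol | O[C@]1(C)[C@@H](O)[C@H](O[Si](C)(C)C(C)(C)C)[C@@H]2C(C)(C)CCC[C@]2(C)[C@@]1(O)CCC=C | intermediate
12 | (5β)-6α-(tert-butyldimethylsilyloxy)-9α,13-epoxy-16-iodo-14,15-dinorlabdane-7β,8α-diol (C13 epimers) | O[C@]1(C)[C@@H](O)[C@H](O[Si](C)(C)C(C)(C)C)[C@@H]2C(C)(C)CCC[C@]2(C)[C@@]12CCC(CI)O2 | intermediate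
13 | 7β-allyl carbonate of 12 | O[C@]1(C)[C@@H](OC(=O)OCC=C)[C@H](O[Si](C)(C)C(C)(C)C)[C@@H]2C(C)(C)CCC[C@]2(C)[C@@]12CCC(CI)O2 | intermediate
14 | 8α-acetate of 13 | CC(=O)O[C@]1(C)[C@@H](OC(=O)OCC=C)[C@H](O[Si](C)(C)C(C)(C)C)[C@@H]2C(C)(C)CCC[C@]2(C)[C@@]12CCC(CI)O2 | intermediate
15 | (5β)-8α-acetoxy-7β-(allyloxycarbonyloxy)-6α-(tert-butyldimethylsilyloxy)-9α,13-epoxy-14,15-dinorlabd-13(16)-ene | CC(=O)O[C@]1(C)[C@@H](OC(=O)OCC=C)[C@H](O[Si](C)(C)C(C)(C)C)[C@@H]2C(C)(C)CCC[C@]2(C)[C@@]12CCC(=C)O2 | intermediate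
16 | vinyloxytrimethylsilane | C=CO[Si](C)(C)C | starting material
17 | 13,16-epoxide of 15 (spiro-epoxide, C13 unassigned) | CC(=O)O[C@]1(C)[C@@H](OC(=O)OCC=C)[C@H](O[Si](C)(C)C(C)(C)C)[C@@H]2C(C)(C)CCC[C@]2(C)[C@@]12CCC3(CO3)O2 | intermediate
18 | (5β,13S)-8α-acetoxy-7β-(allyloxycarbonyloxy)-6α-(tert-butyldimethylsilyloxy)-15-(trimethylsilyloxy)-9α,13;15,16-diepoxylabdane | CC(=O)O[C@]1(C)[C@@H](OC(=O)OCC=C)[C@H](O[Si](C)(C)C(C)(C)C)[C@@H]2C(C)(C)CCC[C@]2(C)[C@@]12CC[C@@]1(CC(O[Si](C)(C)C)OC1)O2 | intermediate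
19 | (5β,13S)-8α-acetoxy-7β-(allyloxycarbonyloxy)-6α-(tert-butyldimethylsilyloxy)-9α,13;15,16-diepoxylabdan-15-ol (C15 anomers) | CC(=O)O[C@]1(C)[C@@H](OC(=O)OCC=C)[C@H](O[Si](C)(C)C(C)(C)C)[C@@H]2C(C)(C)CCC[C@]2(C)[C@@]12CC[C@@]1(CC(O)OC1)O2 | intermediate
20 | 15-O-methanesulfonate of 19 | CC(=O)O[C@]1(C)[C@@H](OC(=O)OCC=C)[C@H](O[Si](C)(C)C(C)(C)C)[C@@H]2C(C)(C)CCC[C@]2(C)[C@@]12CC[C@@]1(CC(OS(C)(=O)=O)OC1)O2 | intermediate
21 | (5β,13S)-8α-acetoxy-7β-(allyloxycarbonyloxy)-6α-(tert-butyldimethylsilyloxy)-9α,13;15,16-diepoxylabd-14-ene | CC(=O)O[C@]1(C)[C@@H](OC(=O)OCC=C)[C@H](O[Si](C)(C)C(C)(C)C)[C@@H]2C(C)(C)CCC[C@]2(C)[C@@]12CC[C@@]1(C=COC1)O2 | intermediate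
22 | (5β,13S)-8α-acetoxy-7β-(allyloxycarbonyloxy)-9α,13;15,16-diepoxylabd-14-en-6α-ol | CC(=O)O[C@]1(C)[C@@H](OC(=O)OCC=C)[C@H](O)[C@@H]2C(C)(C)CCC[C@]2(C)[C@@]12CC[C@@]1(C=COC1)O2 | intermediate
23 | (5β,13S)-8α-acetoxy-7β-(allyloxycarbonyloxy)-9α,13;15,16-diepoxylabd-14-en-6-one | CC(=O)O[C@]1(C)[C@@H](OC(=O)OCC=C)C(=O)[C@@H]2C(C)(C)CCC[C@]2(C)[C@@]12CC[C@@]1(C=COC1)O2 | intermediate
24 | (5β,13S)-8α-acetoxy-7β-hydroxy-9α,13;15,16-diepoxylabd-14-en-6-one | CC(=O)O[C@]1(C)[C@@H](O)C(=O)[C@@H]2C(C)(C)CCC[C@]2(C)[C@@]12CC[C@@]1(C=COC1)O2 | target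

**Totals and risks**

Total step count: 16. Longest linear sequence: 16 steps (1 and 2 to 24).

Steps most likely to fail:

1. Step 12. The facial discrimination at the C13 oxocarbenium carbon may be too small, and proton loss to the endocyclic enol ether or a hydride shift in the epoxide may outrun C–C bond formation. The fallback sets out from 15 and comes back at 21, and forms the two bonds in separate, known operations. Epoxidation with dimethyldioxirane as before gives 17. Opening with Me2AlC≡CSiMe3 (from LiC≡CSiMe3 and Me2AlCl; toluene, −78 → 0 °C), a known C-alkynylation of 1,2-anhydro sugars in which the alkynyl group is delivered from the aluminate on the former epoxide oxygen (the face that the dioxirane attacked, turned towards C8), should give the 13-(trimethylsilylethynyl) 16-alcohol F1. C-desilylation (Bu4NF/AcOH, THF, 0 °C) should give the terminal alkynol F2. Endo-selective cycloisomerisation through a tungsten vinylidene (W(CO)6, Et3N, THF, hν, 50 °C) should then close the dihydrofuran to 21.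

2. Step 1. Enantiocontrol may erode with this slow, hindered 1,1-disubstituted diene. The fallback sets out from 1 and 2 and comes back at 4. A BF3·OEt2-promoted cycloaddition (CH2Cl2, −40 °C; same regiochemistry, racemic) should give 3 together with its enantiomer F3. Luche reduction should give 4 together with its enantiomer F4. Lipase-catalysed kinetic resolution (Candida antarctica lipase B, vinyl acetate, tBuOMe) is then assumed to acylate the unwanted enantiomer to the acetate F5, leaving 4 to be separated; if the enzyme prefers 4, its acetate is separated and methanolysed instead.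

3. Step 7. Attack at the tertiary C8, or a Lewis-acid-induced semipinacol shift of the epoxy alcohol, may compete with SN2 opening at C7. The fallback sets out from 8 and comes back at 11, and avoids the epoxide. Hydrogen-bond-directed dihydroxylation syn to the 9α-hydroxyl (OsO4·TMEDA, 1.05 equiv, CH2Cl2, −78 °C; then aq. NaHSO3) should give the 7α,8α,9α-triol F6, the allylic alkene reacting ahead of the terminal one. Oxidation of the only secondary alcohol (SO3·pyridine, DMSO, iPr2NEt, 0 °C) should give the 7-ketone F7. Hydroxyl-directed reduction (Me4NBH(OAc)3, MeCN/AcOH, −30 °C), with hydride delivered from the α-face by the 8α/9α-hydroxyls, should give the 7β-alcohol 11.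

**Further compounds**
F1 | step 12 | (5β,13S)-8α-acetoxy-7β-(allyloxycarbonyloxy)-6α-(tert-butyldimethylsilyloxy)-9α,13-epoxy-13-[(trimethylsilyl)ethynyl]-14,15-dinorlabdan-16-ol | CC(=O)O[C@]1(C)[C@@H](OC(=O)OCC=C)[C@H](O[Si](C)(C)C(C)(C)C)[C@@H]2C(C)(C)CCC[C@]2(C)[C@@]12CC[C@@](CO)(C#C[Si](C)(C)C)O2
F2 | step 12 | (5β,13S)-8α-acetoxy-7β-(allyloxycarbonyloxy)-6α-(tert-butyldimethylsilyloxy)-9α,13-epoxy-13-ethynyl-14,15-dinorlabdan-16-ol | CC(=O)O[C@]1(C)[C@@H](OC(=O)OCC=C)[C@H](O[Si](C)(C)C(C)(C)C)[C@@H]2C(C)(C)CCC[C@]2(C)[C@@]12CC[C@@](CO)(C#C)O2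
F3 | step 1 | (4aS,8aR)-2,5,5,8a-tetramethyl-4a,5,8,8a-tetrahydronaphthalene-1,4-dione (enantiomer of 3) | CC1=CC(=O)[C@H]2C(C)(C)C=CC[C@@]2(C)C1=O
F4 | step 1 | (4R,4aS,8aR)-4-hydroxy-2,5,5,8a-tetramethyl-4a,5,8,8a-tetrahydronaphthalen-1(4H)-one (enantiomer of 4) | CC1=C[C@@H](O)[C@H]2C(C)(C)C=CC[C@@]2(C)C1=O
F5 | step 1 | acetate of F4 | CC1=C[C@@H](OC(C)=O)[C@H]2C(C)(C)C=CC[C@@]2(C)C1=O
F6 | step 7 | (5β)-6α-(tert-butyldimethylsilyloxy)-14,15-dinorlabd-13(16)-ene-7α,8α,9α-triol | O[C@]1(C)[C@H](O)[C@H](O[Si](C)(C)C(C)(C)C)[C@@H]2C(C)(C)CCC[C@]2(C)[C@@]1(O)CCC=C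
F7 | step 7 | (5β)-6α-(tert-butyldimethylsilyloxy)-8α,9α-dihydroxy-14,15-dinorlabd-13(16)-en-7-one | O[C@]1(C)C(=O)[C@H](O[Si](C)(C)C(C)(C)C)[C@@H]2C(C)(C)CCC[C@]2(C)[C@@]1(O)CCC=C
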